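The target is a cis-fused hydroazulene; its carbons are numbered C1 (methyl-bearing ring-fusion carbon), C2–C4 (rest of the five-membered ring), C5 (ring-fusion CH) and C6–C10 (rest of the seven-membered ring). Everything rests on the ring-fusion bond C1–C5. In a cis-decalin that still has C1 bonded to C6, a pinacol-type 1,2-shift moves the quaternary C1 from the carbinol carbon C6 to C5: ring B contracts to the cyclopentane and ring A expands to the cycloheptenone in one operation. The shift exploits the oxygen on C6 (it becomes the ketone) and sets the cis C1-methyl/C5-H fusion stereospecifically. The precursor, a 6-hydroxy-5-mesyloxy decalin, takes all fifteen carbons from a Diels–Alder reaction of thymoquinone.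

Key step: step 10

Convention: every intermediate keeps the atom numbers of the target (methyl on C1, OH on C2, OH and isopropyl on C4, methyl on C8). β is the face of the C1 methyl, α the other face. In the decalins 6–15, ring A is C1, C6–C10 and ring B is C1–C6. Absolute configuration comes from separating the two camphanate diastereomers formed in step 2; all later stereocentres are substrate-controlled. The target carries two angeloyl groups, so step 14 consumes two equivalents of angelic acid, one per secondary hydroxyl.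

Step 1
Reactants: 1 3-methylbut-2-enal (prenal); 2 (1S,4R)-camphanoyl chloride
Product: 4 (1E)-3-methylbuta-1,3-dien-1-yl (1S,4R)-camphanate, via potassium dienolate 3 (not isolated)
Conditions: KOtBu, THF, −78 °C; then 2, −78 → 0 °C
Reagents that add atoms: none
Why: γ-Deprotonation of the enal gives the extended dienolate, which the acid chloride acylates on oxygen to the (E)-1-acyloxydiene (standard O-acylation route to 1-acyloxy-1,3-dienes); no new stereocentre is formed.

Step 2
Reactants: 4 (1E)-3-methylbuta-1,3-dien-1-yl (1S,4R)-camphanate; 5 thymoquinone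
Product: 6 cis-decalin-2,5-dione with C3=C4 and C8=C9 double bonds (4-isopropyl, 8-methyl, 1β-methyl, 6β-H, 10α-camphanoyloxy)
Conditions: PhMe, BHT (cat.), 110 °C, sealed tube; the two endo diastereomers are separated by crystallisation or chromatography
Reagents that add atoms: none
Why: Thermal endo Diels–Alder reaction of a quinone: the less hindered methyl-bearing double bond should react, the nucleophilic CH2 terminus (C7) of the diene bonds to the unsubstituted C6 so that the oxygenated C10 sits next to the new quaternary C1 ("ortho" rule), suprafacial addition makes C1-methyl and C6-H cis and the endo mode puts the 10-acyloxy group trans to the methyl; the remote camphanate is not expected to bias the diene faces, so both endo diastereomers should form and the one shown is carried on (assignment by X-ray).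

Step 3
Reactants: 6 cis-decalin-2,5-dione
Product: 8 6β-hydroxy derivative of 6 (cis-fused tertiary α-ketol), via sodium enolate 7 (not isolated)
Conditions: NaN(SiMe3)2, THF, −78 °C; then 3-phenyl-2-(phenylsulfonyl)oxaziridine, −78 → −40 °C; aq. NH4Cl
Reagents that add atoms: 3-phenyl-2-(phenylsulfonyl)oxaziridine (Davis oxaziridine), O=S(=O)(c1ccccc1)N1OC1c1ccccc1
Why: Davis α-hydroxylation of a ketone enolate: C6–H is the only sp3 α-hydrogen of either carbonyl, and the oxaziridine should attack the convex β face, cis to the C1 methyl and away from the 10α-acyloxy group; this centre becomes the ketone carbon in step 10, so it matters only for conformation.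

Step 4
Reactants: 8 6β-hydroxy enedione
Product: 9 5α,6β-dihydroxy-3-en-2-one (4-isopropyl, 10α-camphanoyloxy)
Conditions: NaBH4, CeCl3·7H2O, MeOH, −78 °C
Reagents that add atoms: none
Why: Luche 1,2-reduction: the α-ketol carbonyl C5 (activated by cerium chelation with the C6 hydroxyl) should react before the C2 carbonyl, which is shielded by the C1 methyl and the C10 acyloxy group and is the carbonyl of a β-alkyl enone, and hydride delivery on the convex β face gives the 5α-alcohol.

Step 5
Reactants: 9 5α,6β-dihydroxy enone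
Product: 10 3α,4α-epoxy-5α,6β-dihydroxy-2-ketone
Conditions: VO(acac)2 (cat.), t-BuOOH (decane), CH2Cl2, 0 °C → rt
Reagents that add atoms: tert-butyl hydroperoxide, CC(C)(C)OO
Why: Vanadium-catalysed hydroxyl-directed epoxidation: the secondary allylic 5α-alkoxide binds vanadium and delivers oxygen to the α face of C3=C4 (sets C3 and C4); the C8=C9 bond has no free allylic hydroxyl and the tertiary C6–OH is hindered and only homoallylic.

Step 6
Reactants: 10 epoxy ketone diol
Product: 11 5α-mesylate of 10
Conditions: MsCl, Et3N, CH2Cl2, 0 °C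
Reagents that add atoms: methanesulfonyl chloride, CS(=O)(=O)Cl
Why: Sulfonylation through sulfene of the only secondary hydroxyl; the tertiary C6–OH does not react and no stereocentre changes.

Step 7
Reactants: 11 epoxy ketone mesylate
Product: 12 4α,6β-dihydroxy-5α-mesyloxy-2-ketone (C3 now CH2)
Conditions: SmI2, THF/MeOH, −78 °C
Reagents that add atoms: none
Why: SmI2 reduction of an α,β-epoxy ketone: the ketyl cleaves the Cα–O bond (C3–O) and leaves the C4 oxygen, α configuration unchanged, as the tertiary alcohol; mesylate and esters are not touched at −78 °C.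

Step 8
Reactants: 12 β-hydroxy ketone mesylate
Product: 13 2β,4α,6β-triol 5α-mesylate
Conditions: Me4NBH(OAc)3, MeCN/AcOH, −20 °C
Reagents that add atoms: none
Why: Evans–Saksena hydroxyl-directed reduction: the axial 4α-OH exchanges onto boron and delivers hydride to the α face of the C2 ketone, giving the 2β-alcohol (1,3-anti); the equatorial, hindered C6–OH cannot reach the carbonyl.

Step 9
Reactants: 13 triol mesylate
Product: 14 2β-triethylsilyl ether of 13
Conditions: Et3SiOTf, 2,6-lutidine, CH2Cl2, −78 °C
Reagents that add atoms: triethylsilyl trifluoromethanesulfonate, CC[Si](CC)(CC)OS(=O)(=O)C(F)(F)F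
Why: Silylation of the only secondary hydroxyl at low temperature, leaving both tertiary hydroxyls free; this group later distinguishes C2–OH from the two hydroxyls that are acylated.

Step 10
Reactants: 14 2β-triethylsilyloxy-4α,6β-dihydroxy-5α-mesyloxy decalin
Product: 16 cis-fused hydroazulen-6-one (5β-H, 4α-OH, 2β-OSiEt3, 10α-camphanoyloxy, C8=C9), via aluminium alkoxide 15 (not isolated)
Conditions: Et3Al, CH2Cl2, −78 → 0 °C; aq. potassium sodium tartrate
Reagents that add atoms: none
Why: Et3Al turns both tertiary hydroxyls into diethylaluminium alkoxides; the C6 alkoxide pushes, the aluminium-activated equatorial C5 mesylate leaves, and the C6–C1 ring bond, antiperiplanar to C5–O in the chair of ring B, migrates from C6 to C5 in a concerted 1,2-shift that leaves C6 as the ketone. The closest known reactions are the organoaluminium-promoted pinacol-type rearrangement of β-mesyloxy tertiary alcohols and the diol-monosulfonate route from hydronaphthalenes to hydroazulenes (steroid 4-mesyloxy-5-ols to ring-A-nor ring-B-homo ketones). The new C1–C5 bond closes the cyclopentane C1–C5 by contraction of ring B through a bridging three-centre transition state and, in the same event, makes the cycloheptenone by one-carbon expansion of ring A. C1 migrates with retention and C5 is inverted, so the C5 hydrogen, cis to the C1 methyl in 14, stays cis; the cis fusion is therefore dictated by the 5α-oxygen set in step 4, and no other centre is touched. The step needs migration of C1, not of C3 (also antiperiplanar, pushed by the C4 alkoxide), and a shift, not epoxide closure; the quaternary C1 has the far higher migratory aptitude, and C6–O is gauche to the leaving group and cannot displace it from the rear.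

Step 11
Reactants: 16 hydroazulen-6-one
Product: 17 4α,6β-diol (2β-OSiEt3, 10α-camphanoyloxy, C8=C9)
Conditions: Me4NBH(OAc)3, MeCN/AcOH, −20 °C (16 used without delay)
Reagents that add atoms: none
Why: Evans–Saksena reduction of the β-hydroxy ketone: the 4α-hydroxyl delivers hydride to the α face of C6 and gives the 6β-alcohol (1,3-anti), the face a free hydride would not choose on the concave side; the labile β,γ-unsaturated ketone is consumed before it can conjugate or epimerise at C5.

Step 12
Reactants: 17 4α,6β-diol camphanate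
Product: 18 4α,6β,10α-triol (2β-OSiEt3, C8=C9)
Conditions: NaOMe (cat.), MeOH, 40 °C
Reagents that add atoms: none
Why: Methanolysis (transesterification) of the only ester releases the 10α-hydroxyl and the auxiliary; silyl ether and alkene are stable and no stereocentre changes.

Step 13
Reactants: 18 4α,6β,10α-triol
Product: 19 8α,9α-epoxy-4α,6β,10α-triol (2β-OSiEt3)
Conditions: VO(acac)2 (cat.), t-BuOOH (decane), CH2Cl2, 0 °C → rt
Reagents that add atoms: tert-butyl hydroperoxide, CC(C)(C)OO
Why: Vanadium-catalysed hydroxyl-directed epoxidation: the allylic 10α-OH delivers oxygen to the α face of the only alkene C8=C9 (sets C8 and C9), allylic direction being faster than that of the homoallylic 6β-OH.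

Step 14
Reactants: 19 epoxy triol; 20 angelic acid ((Z)-2-methylbut-2-enoic acid)
Product: 23 6β,10α-bis(angeloyloxy)-8α,9α-epoxy-4α-hydroxy-2β-triethylsilyloxy hydroazulene, via mixed anhydride 21 (not isolated), via 6-monoangelate 22 (not isolated)
Conditions: 20 (3 equiv), 2,4,6-Cl3C6H2COCl (3 equiv), Et3N, PhMe, rt; then 19, 80 °C
Reagents that add atoms: angelic acid (second equivalent of 20 for the second hydroxyl), C/C=C(/C)C(=O)O
Why: Yamaguchi-type esterification through the preformed mixed anhydride without DMAP, the established way to make angelates without isomerisation to tiglates: with excess 21 the less hindered 6β-hydroxyl should be acylated first and the neopentyl 10α-hydroxyl second, each taking one angeloyl group, while the tertiary C4–OH should not react.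

Step 15
Reactants: 23 bis-angelate silyl ether
Product: 24 CNP0265715.3
Conditions: Bu4NF, AcOH, THF, 0 °C
Reagents that add atoms: none
Why: Buffered fluoride cleavage of the triethylsilyl ether frees the 2β-hydroxyl; angelates, epoxide and tertiary alcohol should survive these near-neutral conditions.

Compound list
1 | 3-methylbut-2-enal (prenal) | CC(C)=CC=O | starting material
2 | (1S,4R)-camphanoyl chloride ((1S,4R)-4,7,7-trimethyl-3-oxo-2-oxabicyclo[2.2.1]heptane-1-carbonyl chloride) | O=C(Cl)[C@@]12CC[C@@](C)(C(=O)O1)C2(C)C | starting material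
3 | potassium (1E)-3-methylbuta-1,3-dien-1-olate | C=C(C)/C=C/[O-].[K+] | intermediate
4 | (1E)-3-methylbuta-1,3-dien-1-yl (1S,4R)-camphanate | C=C(C)/C=C/OC(=O)[C@@]12CC[C@@](C)(C(=O)O1)C2(C)C | intermediate
5 | thymoquinone (2-isopropyl-5-methyl-1,4-benzoquinone) | CC1=CC(=O)C(C(C)C)=CC1=O | starting material
6 | cis-decalin-2,5-dione, C3=C4 and C8=C9, 4-isopropyl, 8-methyl, 1β-methyl, 6β-H, 10α-camphanoyloxy | CC1=C[C@H](OC(=O)[C@@]34CC[C@@](C)(C(=O)O3)C4(C)C)[C@]2(C)C(=O)C=C(C(C)C)C(=O)[C@@H]2C1 | intermediate
7 | sodium C5-enolate of 6 (C5–O−, C5=C6) | CC1=C[C@H](OC(=O)[C@@]34CC[C@@](C)(C(=O)O3)C4(C)C)[C@]2(C)C(=O)C=C(C(C)C)C([O-])=C2C1.[Na+] | intermediate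
8 | 6β-hydroxy derivative of 6 | CC1=C[C@H](OC(=O)[C@@]34CC[C@@](C)(C(=O)O3)C4(C)C)[C@]2(C)C(=O)C=C(C(C)C)C(=O)[C@]2(O)C1 | intermediate
9 | 5α,6β-dihydroxy-3-en-2-one | CC1=C[C@H](OC(=O)[C@@]34CC[C@@](C)(C(=O)O3)C4(C)C)[C@]2(C)C(=O)C=C(C(C)C)[C@H](O)[C@]2(O)C1 | intermediate
10 | 3α,4α-epoxy-5α,6β-dihydroxy-2-ketone | CC1=C[C@H](OC(=O)[C@@]34CC[C@@](C)(C(=O)O3)C4(C)C)[C@]2(C)C(=O)[C@@H]5O[C@]5(C(C)C)[C@H](O)[C@]2(O)C1 | intermediate
11 | 5α-mesylate of 10 | CC1=C[C@H](OC(=O)[C@@]34CC[C@@](C)(C(=O)O3)C4(C)C)[C@]2(C)C(=O)[C@@H]5O[C@]5(C(C)C)[C@H](OS(C)(=O)=O)[C@]2(O)C1 | intermediate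
12 | 4α,6β-dihydroxy-5α-mesyloxy-2-ketone | CC1=C[C@H](OC(=O)[C@@]34CC[C@@](C)(C(=O)O3)C4(C)C)[C@]2(C)C(=O)C[C@@](O)(C(C)C)[C@H](OS(C)(=O)=O)[C@]2(O)C1 | intermediate
13 | 2β,4α,6β-triol 5α-mesylate | CC1=C[C@H](OC(=O)[C@@]34CC[C@@](C)(C(=O)O3)C4(C)C)[C@]2(C)[C@@H](O)C[C@@](O)(C(C)C)[C@H](OS(C)(=O)=O)[C@]2(O)C1 | intermediate
14 | 2β-triethylsilyl ether of 13 | CC1=C[C@H](OC(=O)[C@@]34CC[C@@](C)(C(=O)O3)C4(C)C)[C@]2(C)[C@@H](O[Si](CC)(CC)CC)C[C@@](O)(C(C)C)[C@H](OS(C)(=O)=O)[C@]2(O)C1 | intermediate
15 | 4,6-bis(diethylaluminium) alkoxide of 14 | CC1=C[C@H](OC(=O)[C@@]34CC[C@@](C)(C(=O)O3)C4(C)C)[C@]2(C)[C@@H](O[Si](CC)(CC)CC)C[C@@](O[Al](CC)CC)(C(C)C)[C@H](OS(C)(=O)=O)[C@]2(O[Al](CC)CC)C1 | intermediate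
16 | cis-fused hydroazulen-6-one, 5β-H, 4α-OH, 2β-OSiEt3, 10α-camphanoyloxy, C8=C9 | CC1=C[C@H](OC(=O)[C@@]34CC[C@@](C)(C(=O)O3)C4(C)C)[C@@]2(C)[C@@H](C(=O)C1)[C@](O)(C(C)C)C[C@@H]2O[Si](CC)(CC)CC | intermediate
17 | 6β-alcohol from 16 (4α,6β-diol) | CC1=C[C@H](OC(=O)[C@@]34CC[C@@](C)(C(=O)O3)C4(C)C)[C@@]2(C)[C@@H]([C@@H](O)C1)[C@](O)(C(C)C)C[C@@H]2O[Si](CC)(CC)CC | intermediate
18 | 4α,6β,10α-triol, 2β-OSiEt3, C8=C9 | CC1=C[C@H](O)[C@@]2(C)[C@@H]([C@@H](O)C1)[C@](O)(C(C)C)C[C@@H]2O[Si](CC)(CC)CC | intermediate
19 | 8α,9α-epoxy-4α,6β,10α-triol, 2β-OSiEt3 | O[C@H]1C[C@]2(C)O[C@@H]2[C@H](O)[C@@]2(C)[C@@H]1[C@](O)(C(C)C)C[C@@H]2O[Si](CC)(CC)CC | intermediate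
20 | angelic acid ((Z)-2-methylbut-2-enoic acid) | C/C=C(/C)C(=O)O | starting material
21 | angelic 2,4,6-trichlorobenzoic anhydride | C/C=C(/C)C(=O)OC(=O)c1c(Cl)cc(Cl)cc1Cl | intermediate
22 | 6β-angeloyloxy-8α,9α-epoxy-4α,10α-dihydroxy-2β-triethylsilyloxy hydroazulene (6-monoangelate of 19) | C/C=C(/C)C(=O)O[C@H]1C[C@]2(C)O[C@@H]2[C@H](O)[C@@]2(C)[C@@H]1[C@](O)(C(C)C)C[C@@H]2O[Si](CC)(CC)CC | intermediate
23 | 6β,10α-bis(angeloyloxy)-8α,9α-epoxy-4α-hydroxy-2β-triethylsilyloxy hydroazulene | C/C=C(/C)C(=O)O[C@H]1C[C@]2(C)O[C@@H]2[C@H](OC(=O)/C(C)=C\C)[C@@]2(C)[C@@H]1[C@](O)(C(C)C)C[C@@H]2O[Si](CC)(CC)CC | intermediate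
24 | CNP0265715.3: 6β,10α-bis(angeloyloxy)-8α,9α-epoxy-2β,4α-diol, 5β-H; (1S,2S,4R,5S,6S,8S,9R,10R) in the numbering used here | C/C=C(/C)C(=O)O[C@H]1C[C@]2(C)O[C@@H]2[C@H](OC(=O)/C(C)=C\C)[C@@]2(C)[C@@H]1[C@](O)(C(C)C)C[C@@H]2O | target

Total step count: 15. Longest linear sequence: 15 steps (from prenal 1; thymoquinone 5 and angelic acid 20 enter as purchased materials).

Steps most likely to fail

Step 10 (key step). What may go wrong: migration of the wrong ring bond, because the C4 aluminium alkoxide can also push and C3 is likewise antiperiplanar to the mesylate, which would contract ring B to an acylcyclopentane; ethyl or hydride transfer from aluminium to the new ketone; conjugation of its β,γ double bond. Fallback, from 14 back to 16: the competing hydroxyl is masked and the shift is driven by a single potassium alkoxide. The less hindered tertiary C4 hydroxyl of 14 would be silylated (Me3SiOTf, Et3N, −78 °C) to the 4-O-trimethylsilyl ether of 14, F3. KN(SiMe3)2 (1 equiv, THF, −78 → 0 °C) would then deprotonate the only free hydroxyl (C6) and should trigger the same 1,2-shift to the 4-O-trimethylsilyl ether of 16, F4. PPTS in MeOH at 0 °C should remove the tertiary trimethylsilyl ether while the secondary triethylsilyl ether stays, giving 16.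

Step 5. What may go wrong: slow oxygen transfer to the electron-poor enone double bond, and delivery to the β face by the tertiary C6 hydroxyl. Fallback, from 9 back to 12: the oxygen is brought to C4 by a covalent tether instead of an epoxide. 9 would be treated with phenylboronic acid (cat. i-Pr2NH, 4 Å molecular sieves, PhMe); the boronic acid hemiester of the C5 hydroxyl adds its B–OH oxygen to C4 in an intramolecular oxa-Michael reaction, which can only give the cis-fused cyclic phenylboronate of the 4α,5α-diol, F1. Oxidative removal of boron (aq. H2O2, NaHCO3, THF) should give the 4α,5α,6β-trihydroxy-2-ketone, F2, and mesylation of its only secondary hydroxyl (MsCl, Et3N) gives 12; steps 5–7 are replaced.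

Step 14. What may go wrong: incomplete acylation of the hindered C10 hydroxyl beside the epoxide, so that the reaction stalls at the monoangelate, and Z-to-E isomerisation of the angeloyl group on prolonged heating. Fallback, from 19 back to 23: the Z double bonds are made after the ester bonds. 19 would be acylated at both secondary hydroxyls with two equivalents of 2-[bis(2,2,2-trifluoroethoxy)phosphoryl]propanoic acid (DCC, DMAP, CH2Cl2) to the 6,10-bis(phosphonopropanoate) of 19, F5. A twofold Still–Gennari olefination with acetaldehyde (KN(SiMe3)2, 18-crown-6, THF, −78 °C) should then form both (Z)-2-methylbut-2-enoates and give 23.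

Further compounds
F1 | step 5 | cyclic phenylboronate of the 4α,5α-diol (C3 = CH2, 2-ketone, 6β-OH, 10α-camphanoyloxy decalin) | CC1=C[C@H](OC(=O)[C@@]34CC[C@@](C)(C(=O)O3)C4(C)C)[C@]2(C)C(=O)C[C@]5(C(C)C)OB(c6ccccc6)O[C@@H]5[C@]2(O)C1
F2 | step 5 | 4α,5α,6β-trihydroxy-2-ketone (10α-camphanoyloxy decalin) | CC1=C[C@H](OC(=O)[C@@]34CC[C@@](C)(C(=O)O3)C4(C)C)[C@]2(C)C(=O)C[C@@](O)(C(C)C)[C@H](O)[C@]2(O)C1
F3 | step 10 | 4-O-trimethylsilyl ether of 14 | CC1=C[C@H](OC(=O)[C@@]34CC[C@@](C)(C(=O)O3)C4(C)C)[C@]2(C)[C@@H](O[Si](CC)(CC)CC)C[C@@](O[Si](C)(C)C)(C(C)C)[C@H](OS(C)(=O)=O)[C@]2(O)C1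
F4 | step 10 | 4-O-trimethylsilyl ether of 16 | CC1=C[C@H](OC(=O)[C@@]34CC[C@@](C)(C(=O)O3)C4(C)C)[C@@]2(C)[C@@H](C(=O)C1)[C@](O[Si](C)(C)C)(C(C)C)C[C@@H]2O[Si](CC)(CC)CC
F5 | step 14 | 6,10-bis{2-[bis(2,2,2-trifluoroethoxy)phosphoryl]propanoate} of 19 | CC(C(=O)O[C@H]1C[C@]2(C)O[C@@H]2[C@H](OC(=O)C(C)P(=O)(OCC(F)(F)F)OCC(F)(F)F)[C@@]2(C)[C@@H]1[C@](O)(C(C)C)C[C@@H]2O[Si](CC)(CC)CC)P(=O)(OCC(F)(F)F)OCC(F)(F)F
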